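**Proposed synthesis of the target (25): an iminium-catalysed Diels–Alder reaction builds ring A, limonene-1,2-diol supplies ring B, and a Negishi coupling joins them (18 steps, longest linear sequence 13)**

Atom labels used throughout: ring A carbons are C1a–C6a (C1a carries the linker, C2a the isopropenyl group, C5a is the tertiary carbinol, C6a the secondary carbinol). C8 is the linker CH2 and C7 the sp2 carbon that carries the exocyclic methylene. Ring B carbons are C1b–C6b (C1b is bonded to C7, C4b is the tertiary carbinol, C5b carries bromine).

## Analysis of the target

The target (25) consists of two separate cyclohexane rings that are joined only through the C8 methylene and the C7 methylidene carbon, so that no fused or bridged ring system relays stereochemistry from one ring to the other. Ring A carries four contiguous stereocentres: the C6a oxygen is cis to the C1a side chain, C1a and C2a are trans, and the C5a hydroxyl is trans to the C6a hydroxyl, which makes the diol trans-diaxial in the chair that keeps both carbon substituents equatorial. Ring B carries three stereocentres: the C5b bromide is cis both to the C4b hydroxyl and to the C1b substituent, that is, an equatorial bromide beside an axial tertiary alcohol. This cis-bromohydrin cannot come from opening a bromonium ion or an epoxide, because both openings are anti. The sensitive groups are two tertiary alcohols (ionisation and dehydration in acid), a secondary bromide next to a tertiary alcohol (ring contraction or elimination with base or halophilic metals) and two 1,1-disubstituted alkenes (isomerisation in acid, attack by electrophilic oxidants). The difficulty is therefore twofold: each ring has to be made as a single enantiomer on its own and joined without touching a stereocentre, and ring A needs an oxygenated stereotetrad that no common terpene supplies. The strategy rests on the triad C6a–C1a–C2a: an oxygen-bearing carbon cis to a carbon substituent that is trans to a second carbon substituent is the endo, ortho adduct of a 1-oxygenated 2-methylbutadiene with an E-enal. In that adduct the formyl carbon is C8, the second acceptor group is a masked isopropenyl group, and the methyl-bearing alkene C4a=C5a sits where the tertiary carbinol is needed.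

## Retrosynthetic reasoning

25 from 24. The last operation only removes three silyl ethers. The tertiary alcohols and the bromohydrin are kept masked until the end, so that no C–C bond or stereocentre has to be made on the free polyol.

24 from 14 and 22 (bond C8–C7). The cut is placed between the sp3 linker carbon and the sp2 carbon because this bond creates no stereocentre and separates the molecule into two rings that can each be made enantiopure. C8 arrives as a primary iodide (14, used as its alkylzinc 23), C7 and its methylene as the enol triflate 22. The forward reaction has to join a β-branched primary alkyl metal to a hindered 1,1-disubstituted enol triflate without β-hydride elimination and without disturbing the secondary bromide.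

22 from 20 from 18. The enol triflate comes from the methyl ketone 20 by kinetic enolisation at the methyl group, and the ketone from the isopropenyl group of 18 by ozonolysis. The isopropenyl carbon bonded to the ring thus becomes C7, and only the terminal methylene is lost and re-made.

18 from 17, 16 and 15 (bond C5b–Br). Because anti additions cannot give the cis-bromohydrin, the bromide is introduced by substitution with inversion at the axial secondary hydroxyl of the trans-diaxial diol 15, which already holds C1b and C4b in the right configuration. The tertiary oxygen must be silylated first (16, then selective release of the secondary hydroxyl in 17) so that it cannot close an epoxide. The inversion is placed at the start of the short branch, on inexpensive material, and not on the coupled product. Once inverted, the bromide is equatorial, has no antiperiplanar hydrogen and cannot be reached from the rear by the enolate of 20, so it should survive the later steps.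

14 from 13, 12 and 11 (C8–I). The iodide is made from the primary alcohol 12 after selective removal of the primary silyl ether of 11. The tertiary hydroxyl is silylated last (14) so that no acidic proton is present when the organozinc is formed.

11 from 10, 9 and 8 (C5a–O, C4a–H). The tertiary carbinol is traced to the trisubstituted epoxide 10/9, opened by hydride at the less substituted carbon C4a. The epoxide comes from the cyclohexene 8 by peracid attack on the face opposite the C6a silyloxy group, which fixes C5a with its hydroxyl trans to the C6a oxygen. The epoxidation is placed at the ketone stage (8 to 9), before the isopropenyl group exists (10), so that no second alkene competes.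

8 from 7, 6 and 5 (ester to acetyl). The isopropenyl group is traced to the ethyl ester of 5 through the Weinreb amide 6/7 and the methyl ketone 8. Amide formation also removes the acetate, so both hydroxyls can be silylated in one operation (7).

5 from 4 from 2 and 3 (bonds C1a–C6a and C2a–C3a). The cyclohexene 4 is the Diels–Alder adduct of the dienyl acetate 2 and the enal ester 3. This is the only disconnection that makes ring A and three of its stereocentres at once from achiral four- and five-carbon pieces. The aldehyde is reduced in the same flask to the alcohol 5, because a β-acetoxy aldehyde is prone to elimination and epimerisation.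

2 from 1. The diene is the dienol acetate of the α-methyl enal 1. Since 1 has no α-hydrogen, enolisation can only occur towards the γ-carbon.

## Alternatives that were turned down

Alternative 1: Here ring A is joined to C8 by a tethered de Mayo sequence. The bonds cut are C1a–C8 and the bond from C2a to the acetyl carbon, which leads back to the hydroxy 1,5-diketone A2 and from there to the enol ether A1, in which the C6a oxygen of a ring-A cyclohexenol is the alkoxy group of a β-alkoxy enone whose acyl group carries ring B. In the forward direction A1 is irradiated with a triplet sensitiser, the short tether forces the crossed [2+2] mode and delivers C8 to C1a on the face of the C6a oxygen, aqueous acid opens the cyclobutane by retro-aldol cleavage, and equilibration at C2a gives A2. In its favour, the inter-ring bond and the cis relation of C6a and C1a come from one event, and both methylidene groups could then be made by one double methylenation. Against it, A1 is the enol ether of an unsymmetrical 1,3-diketone with a hindered secondary allylic alcohol, so its regioselective preparation is uncertain. The stereocentres C5a and C6a must exist in enantiopure form before the key step, which itself sets only C1a. The straight [2+2] mode and alkene isomerisation can compete, and the 1,5-diketone A2 can undergo intramolecular aldol reaction during methylenation. On convergence this alternative is stronger than the chosen route, which needs a separate sp3–sp2 coupling. The chosen strategy offers instead three stereocentres of ring A set by a catalyst from achiral commercial pieces, with no pre-formed chiral ring A.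

Alternative 2: Here ring B is built by a Diels–Alder reaction on a finished ring A. The bonds cut are C1b–C6b and C2b–C3b, leading back to the ring-A vinyl ketone A3 and isoprene A4. In the forward direction a chiral cationic oxazaborolidine activates A3, and A4 adds with para orientation to give the 4-methylcyclohex-3-enyl ketone A5, with C1b set by the catalyst. In its favour, this reaction type is well understood for vinyl ketones, reagent control should override the distant ring-A stereocentres, and C7 is already in place as a ketone, so ozonolysis, enol triflate formation and cross-coupling are not needed. Against it, the key step makes one stereocentre in the simpler ring and leaves the four stereocentres of ring A to be made beforehand and carried through as A3. The C4b=C5b alkene of A5 must then become the cis-bromohydrin, which anti additions cannot give, and a 4-substituted 1-methylcyclohexene offers almost no facial bias for epoxidation or dihydroxylation. On the ring-B side this alternative is shorter and sets C1b catalytically, where the chosen route relies on the chiral pool. The chosen strategy takes C1b and C4b from 15 with full control, leaves only C5b to be corrected, and spends its key step on ring A, where the stereochemical problem lies.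

Alternative 3: Here ring A is closed by a conjugate ene reaction. The bond cut is C1a–C2a together with a hydrogen shift, leading back from the cyclised ketone A7 to the acyclic E-enone A6, which carries the C7 ketone, the alkene C8=C1a and a remote prenyl group. In the forward direction an alkylaluminium dichloride activates the enone, the prenyl alkene attacks C1a, a methyl hydrogen passes to C8, and the six-membered ring closes with the isopropenyl group unveiled directly. In its favour, the isopropenyl group needs no functional-group interconversion, ring B and C7 are already attached, and the route mirrors a plausible biogenesis. Against it, A6 must carry the tertiary and secondary silyloxy stereocentres C5a and C6a, made separately in an acyclic chain. The target needs the C6a oxygen axial and cis to the C1a side chain, so the productive chair has both silyloxy groups axial, while the competing chair with equatorial oxygens leads to a diastereomer. A γ-silyloxy enone under a strong Lewis acid also risks ionisation and loss of the silyl group. On step economy at the isopropenyl group and on convergence this alternative is stronger. The chosen strategy sets the triad C6a–C1a–C2a by the endo and ortho rules and by a catalyst, not by a conformational preference that here points the wrong way.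

Key step: step 2

Assumption: 2 is used as its E isomer, the expected main product of step 1; a Z isomer cannot adopt the s-cis conformation and would pass through step 2 unchanged.

## Route

Step 1
Reactants: 1 (E)-2-methylbut-2-enal (tiglic aldehyde)
Product: 2 (E)-2-methylbuta-1,3-dien-1-yl acetate
Conditions: isopropenyl acetate, TsOH·H2O (cat.), Cu(OAc)2 (cat.), 100 °C, acetone distilled off
Reagents that add atoms: isopropenyl acetate, CC(=C)OC(C)=O
Why: Acid-catalysed enol acetylation by transesterification; the α-carbon of 1 has no hydrogen, so enolisation can only take a γ-hydrogen and gives the 1-acetoxydiene, with the E isomer (acetoxy trans to vinyl) expected to predominate.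

Step 2
Reactants: 2 (E)-2-methylbuta-1,3-dien-1-yl acetate; 3 ethyl (E)-4-oxobut-2-enoate
Product: 5 ethyl (1S,5R,6S)-5-acetoxy-6-(hydroxymethyl)-4-methylcyclohex-3-ene-1-carboxylate, via cycloadduct aldehyde 4 (not isolated)
Conditions: (5S)-5-benzyl-2,2,3-trimethylimidazolidin-4-one·HCl (20 mol %), MeCN/H2O 95:5, −10 °C; then EtOH, NaBH4, 0 °C
Reagents that add atoms: none
Why: The secondary amine condenses with the aldehyde of 3 (not with the ester) to an E-configured iminium ion, whose lowered LUMO reacts with the s-cis diene 2 in a concerted, asynchronous [4+2] cycloaddition; hydrolysis releases aldehyde 4 and the catalyst, and borohydride then reduces the aldehyde (not the esters) before the β-acetoxy aldehyde can eliminate acetic acid or epimerise. The closest known reaction type is the imidazolidinone-catalysed Diels–Alder reaction of enals with 1-acyloxybutadienes. Ring A is closed as a cyclohexene by this suprafacial [4+2] addition, which forms C1a–C6a and C2a–C3a. Regiochemistry: the iminium ion places the largest LUMO coefficient on the ester-bearing carbon, which bonds to the unsubstituted diene terminus (largest HOMO coefficient, opposite the acetoxy donor), so the acetoxy carbon ends next to the formyl carbon. C2a is set trans to C1a by the E geometry of 3, which a concerted addition preserves. C6a is set cis to C1a by the endo position of the iminium group under the diene together with the E geometry of 2. The absolute configuration at C1a comes from the catalyst: the iminium alkene lies away from the gem-dimethyl carbon, the benzyl group covers one face, and the diene adds to the other. The step needs chemoselective activation of the aldehyde, ortho regiochemistry and endo selectivity; the much stronger acceptor character of the iminium ion compared with the ester, and the 1-acetoxy donor of 2, secure them.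

Step 3
Reactants: 5 ethyl (1S,5R,6S)-5-acetoxy-6-(hydroxymethyl)-4-methylcyclohex-3-ene-1-carboxylate
Product: 6 (1S,5R,6S)-5-hydroxy-6-(hydroxymethyl)-N-methoxy-N,4-dimethylcyclohex-3-ene-1-carboxamide
Conditions: MeNH(OMe)·HCl, iPrMgCl (excess), THF, −20 → 0 °C
Reagents that add atoms: N,O-dimethylhydroxylamine hydrochloride, CNOC.Cl
Why: Aminolysis of the ethyl ester by the magnesium amide (Weinreb amide formation); the same reagent cleaves the acetate, and any lactone formed from the C8 alkoxide is opened to the same amide. C2a stays trans to C1a because that is the more stable arrangement.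

Step 4
Reactants: 6 (1S,5R,6S)-5-hydroxy-6-(hydroxymethyl)-N-methoxy-N,4-dimethylcyclohex-3-ene-1-carboxamide
Product: 7 (1S,5R,6S)-5-(tert-butyldimethylsilyloxy)-6-[(tert-butyldimethylsilyloxy)methyl]-N-methoxy-N,4-dimethylcyclohex-3-ene-1-carboxamide
Conditions: TBSOTf (2.5 equiv), 2,6-lutidine, CH2Cl2, −78 → 0 °C
Reagents that add atoms: tert-butyldimethylsilyl triflate, CC(C)(C)[Si](C)(C)OS(=O)(=O)C(F)(F)F
Why: Silylation of the primary and the hindered secondary hydroxyl with the silyl triflate; it blocks lactonisation, and the bulky C6a silyl ether later shields the upper face of the ring alkene.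

Step 5
Reactants: 7 the bis-silylated Weinreb amide
Product: 8 1-[(1S,5R,6S)-5-(tert-butyldimethylsilyloxy)-6-[(tert-butyldimethylsilyloxy)methyl]-4-methylcyclohex-3-en-1-yl]ethan-1-one
Conditions: MeMgBr, THF, 0 °C
Reagents that add atoms: methylmagnesium bromide, C[Mg]Br
Why: Weinreb ketone synthesis; the chelated tetrahedral adduct holds until work-up, so addition stops at the methyl ketone.

Step 6
Reactants: 8 the ring-A methyl ketone
Product: 9 the C4a–C5a epoxide of 8, oxirane oxygen on the ring face opposite the C6a silyloxy group (configuration as in the SMILES)
Conditions: mCPBA, NaHCO3, CH2Cl2, 0 °C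
Reagents that add atoms: 3-chloroperoxybenzoic acid, OOC(=O)c1cccc(Cl)c1
Why: Prilezhaev epoxidation of the only alkene, which for a trisubstituted alkene is far faster than Baeyer–Villiger oxidation of the ketone. The C6a silyloxy group is pseudoaxial (cis to the equatorial C1a substituent, and relieving allylic strain with the C5a methyl) and covers the upper face, so oxygen is delivered from below and C5a is set with its methyl group cis to the C6a oxygen.

Step 7
Reactants: 9 the epoxy ketone
Product: 10 the epoxide carrying an isopropenyl group at C2a (acetyl of 9 converted to prop-1-en-2-yl)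
Conditions: Ph3PCH3Br, KOtBu, THF, 0 °C → rt
Reagents that add atoms: methyltriphenylphosphonium bromide, C[P+](c1ccccc1)(c1ccccc1)c1ccccc1.[Br-]
Why: Wittig methylenation of the methyl ketone, done after the epoxidation so that no second alkene competes for the peracid; the non-stabilised ylide does not open a trisubstituted epoxide, and C2a is already in its stable trans configuration.

Step 8
Reactants: 10 the epoxy alkene
Product: 11 (1R,2R,3S,4S)-2-(tert-butyldimethylsilyloxy)-3-[(tert-butyldimethylsilyloxy)methyl]-1-methyl-4-(prop-1-en-2-yl)cyclohexan-1-ol
Conditions: LiEt3BH, THF, 0 °C → rt; H2O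
Reagents that add atoms: none
Why: SN2 opening of the epoxide by hydride at the less substituted carbon C4a, in the trans-diaxial sense (Fürst–Plattner rule), which leads directly to the chair with the C1a and C2a substituents equatorial. The C5a–O bond is not broken, so the tertiary hydroxyl stays trans to the C6a oxygen.

Step 9
Reactants: 11 the bis-silyl tertiary alcohol
Product: 12 (1R,2R,3S,4S)-2-(tert-butyldimethylsilyloxy)-3-(hydroxymethyl)-1-methyl-4-(prop-1-en-2-yl)cyclohexan-1-ol
Conditions: HF·pyridine, pyridine, THF, 0 °C
Reagents that add atoms: none
Why: Selective desilylation: the primary silyl ether is cleaved much faster than the secondary one, which is flanked by a quaternary and a branched carbon.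

Step 10
Reactants: 12 the primary alcohol
Product: 13 (1R,2R,3R,4S)-2-(tert-butyldimethylsilyloxy)-3-(iodomethyl)-1-methyl-4-(prop-1-en-2-yl)cyclohexan-1-ol
Conditions: I2, PPh3, imidazole, CH2Cl2, 0 °C → rt
Reagents that add atoms: iodine, II
Why: Appel-type iodination; the primary alkoxyphosphonium ion is displaced by iodide, while the tertiary alcohol does not react and, being trans to the CH2 group, cannot cyclise onto it.

Step 11
Reactants: 13 the iodo alcohol
Product: 14 the triethylsilyl ether of 13 at the C5a oxygen (C8 iodide, C6a OTBS, C5a OTES)
Conditions: TESOTf, 2,6-lutidine, CH2Cl2, −78 → 0 °C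
Reagents that add atoms: triethylsilyl triflate, CC[Si](CC)(CC)OS(=O)(=O)C(F)(F)F
Why: Silylation of the tertiary alcohol with the silyl triflate removes the only acidic proton before the organozinc is made.

Step 12
Reactants: 15 (1S,2S,4R)-limonene-1,2-diol
Product: 16 (1S,2S,4R)-1-methyl-4-(prop-1-en-2-yl)-1,2-bis(triethylsilyloxy)cyclohexane
Conditions: TESOTf (2.5 equiv), 2,6-lutidine, CH2Cl2, −78 → 0 °C
Reagents that add atoms: triethylsilyl triflate, CC[Si](CC)(CC)OS(=O)(=O)C(F)(F)F
Why: Exhaustive silylation; the triflate reagent is needed to reach the tertiary hydroxyl.

Step 13
Reactants: 16 the bis-triethylsilyl ether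
Product: 17 (1S,2S,5R)-2-methyl-5-(prop-1-en-2-yl)-2-(triethylsilyloxy)cyclohexan-1-ol
Conditions: PPTS (cat.), MeOH/CH2Cl2, 0 °C
Reagents that add atoms: none
Why: Acid-catalysed methanolysis removes the secondary triethylsilyl ether faster than the tertiary one, which is shielded by the methyl group on its quaternary carbon.

Step 14
Reactants: 17 the secondary alcohol with silylated tertiary oxygen
Product: 18 (1S,2R,4R)-2-bromo-1-methyl-4-(prop-1-en-2-yl)-1-(triethylsilyloxy)cyclohexane
Conditions: CBr4, PPh3, toluene, rt → 60 °C
Reagents that add atoms: carbon tetrabromide, BrC(Br)(Br)Br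
Why: Appel bromination; the axial alkoxyphosphonium ion is displaced by bromide in an SN2 reaction with inversion, so the bromide ends equatorial and cis to both the C4b oxygen and the C1b substituent, and the silylated tertiary oxygen cannot close an epoxide. The closest known cases are axial secondary alcohols beside quaternary carbons in terpenoid rings, which give equatorial bromides under these conditions.

Step 15
Reactants: 18 the bromo alkene
Product: 20 1-[(1R,3R,4S)-3-bromo-4-methyl-4-(triethylsilyloxy)cyclohexyl]ethan-1-one, via secondary ozonide 19 (not isolated)
Conditions: O3, CH2Cl2, −78 °C; then Me2S, −78 °C → rt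
Reagents that add atoms: ozone, [O-][O+]=O
Why: Ozonolysis of the only alkene with reductive work-up gives the methyl ketone; the bromide and the silyl ether are inert and C1b is not touched.

Step 16
Reactants: 20 the ring-B methyl ketone
Product: 22 1-[(1R,3R,4S)-3-bromo-4-methyl-4-(triethylsilyloxy)cyclohexyl]ethenyl trifluoromethanesulfonate, via potassium enolate 21 (not isolated)
Conditions: KHMDS, THF, −78 °C; then PhNTf2, −78 → 0 °C
Reagents that add atoms: N-phenylbis(trifluoromethanesulfonimide), O=S(=O)(N(c1ccccc1)S(=O)(=O)C(F)(F)F)C(F)(F)F
Why: Kinetic deprotonation at the methyl group and O-sulfonylation give the 1,1-disubstituted enol triflate; C1b is not enolised and is in any case in its stable all-equatorial configuration. The equatorial C–Br bond has no antiperiplanar hydrogen and its rear side cannot be reached by the enolate.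

Step 17
Reactants: 14 the ring-A iodide; 22 the ring-B enol triflate
Product: 24 the coupled tris-silyl ether (C6a OTBS, C5a OTES, C4b OTES; C8–C7 bond formed), via alkylzinc iodide 23 (not isolated)
Conditions: 14, Zn dust (activated with BrCH2CH2Br and TMSCl), LiCl, THF, 40 °C; supernatant added to 22, PdCl2(dppf) (5 mol %), THF/NMP, 50 °C
Reagents that add atoms: none
Why: Negishi coupling; zinc inserts into the primary C–I bond, zerovalent palladium adds to the enol triflate, and transmetalation followed by reductive elimination forms C8–C7, with the bidentate phosphine favouring reductive elimination over β-hydride elimination. The unactivated secondary bromide and the silyl ethers are inert, and no stereocentre is formed or touched.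

Step 18
Reactants: 24 the coupled tris-silyl ether
Product: 25 (1R,2R,3R,4S)-3-{2-[(1R,3R,4S)-3-bromo-4-hydroxy-4-methylcyclohexyl]prop-2-en-1-yl}-1-methyl-4-(prop-1-en-2-yl)cyclohexane-1,2-diol
Conditions: HF·pyridine, THF, 0 °C → rt
Reagents that add atoms: none
Why: Fluoride cleaves all three silyl ethers under weakly acidic conditions; a basic fluoride source is avoided because an alkoxide beside the bromide could trigger ring contraction, while the alkenes and tertiary alcohols tolerate this medium.

## Compound list

1 | (E)-2-methylbut-2-enal (tiglic aldehyde) | C/C=C(\C)C=O | starting material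
2 | (E)-2-methylbuta-1,3-dien-1-yl acetate | C=C/C(C)=C/OC(C)=O | intermediate
3 | ethyl (E)-4-oxobut-2-enoate | O=C/C=C/C(=O)OCC | starting material
4 | ethyl (1S,5R,6R)-5-acetoxy-6-formyl-4-methylcyclohex-3-ene-1-carboxylate (not isolated) | O=C[C@@H]1[C@@H](C(=O)OCC)CC=C(C)[C@@H]1OC(C)=O | intermediate
5 | ethyl (1S,5R,6S)-5-acetoxy-6-(hydroxymethyl)-4-methylcyclohex-3-ene-1-carboxylate | OC[C@@H]1[C@@H](C(=O)OCC)CC=C(C)[C@@H]1OC(C)=O | intermediate
6 | (1S,5R,6S)-5-hydroxy-6-(hydroxymethyl)-N-methoxy-N,4-dimethylcyclohex-3-ene-1-carboxamide | OC[C@@H]1[C@@H](C(=O)N(C)OC)CC=C(C)[C@@H]1O | intermediate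
7 | bis-TBS ether of 6 | CC(C)(C)[Si](C)(C)OC[C@@H]1[C@@H](C(=O)N(C)OC)CC=C(C)[C@@H]1O[Si](C)(C)C(C)(C)C | intermediate
8 | ring-A methyl ketone (bis-TBS) | CC(C)(C)[Si](C)(C)OC[C@@H]1[C@@H](C(C)=O)CC=C(C)[C@@H]1O[Si](C)(C)C(C)(C)C | intermediate
9 | epoxy ketone, oxirane anti to the C6a silyloxy group | CC(C)(C)[Si](C)(C)OC[C@@H]1[C@@H](C(C)=O)C[C@H]2O[C@@]2(C)[C@@H]1O[Si](C)(C)C(C)(C)C | intermediate
10 | epoxide with isopropenyl group at C2a | CC(C)(C)[Si](C)(C)OC[C@@H]1[C@@H](C(C)=C)C[C@H]2O[C@@]2(C)[C@@H]1O[Si](C)(C)C(C)(C)C | intermediate
11 | (1R,2R,3S,4S)-2-(TBS-oxy)-3-[(TBS-oxy)methyl]-1-methyl-4-(prop-1-en-2-yl)cyclohexan-1-ol | CC(C)(C)[Si](C)(C)OC[C@@H]1[C@@H](C(C)=C)CC[C@@](C)(O)[C@@H]1O[Si](C)(C)C(C)(C)C | intermediate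
12 | (1R,2R,3S,4S)-2-(TBS-oxy)-3-(hydroxymethyl)-1-methyl-4-(prop-1-en-2-yl)cyclohexan-1-ol | OC[C@@H]1[C@@H](C(C)=C)CC[C@@](C)(O)[C@@H]1O[Si](C)(C)C(C)(C)C | intermediate
13 | (1R,2R,3R,4S)-2-(TBS-oxy)-3-(iodomethyl)-1-methyl-4-(prop-1-en-2-yl)cyclohexan-1-ol | IC[C@@H]1[C@@H](C(C)=C)CC[C@@](C)(O)[C@@H]1O[Si](C)(C)C(C)(C)C | intermediate
14 | ring-A iodide, C5a OTES, C6a OTBS | IC[C@@H]1[C@@H](C(C)=C)CC[C@@](C)(O[Si](CC)(CC)CC)[C@@H]1O[Si](C)(C)C(C)(C)C | intermediate
15 | (1S,2S,4R)-limonene-1,2-diol | C=C(C)[C@@H]1CC[C@](C)(O)[C@@H](O)C1 | starting material
16 | (1S,2S,4R)-1-methyl-4-(prop-1-en-2-yl)-1,2-bis(triethylsilyloxy)cyclohexane | C=C(C)[C@@H]1CC[C@](C)(O[Si](CC)(CC)CC)[C@@H](O[Si](CC)(CC)CC)C1 | intermediate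
17 | (1S,2S,5R)-2-methyl-5-(prop-1-en-2-yl)-2-(triethylsilyloxy)cyclohexan-1-ol | C=C(C)[C@@H]1CC[C@](C)(O[Si](CC)(CC)CC)[C@@H](O)C1 | intermediate
18 | (1S,2R,4R)-2-bromo-1-methyl-4-(prop-1-en-2-yl)-1-(triethylsilyloxy)cyclohexane | C=C(C)[C@@H]1CC[C@](C)(O[Si](CC)(CC)CC)[C@H](Br)C1 | intermediate
19 | secondary ozonide of 18 (1,2,4-trioxolane, not isolated) | CC1(OCOO1)[C@@H]1CC[C@](C)(O[Si](CC)(CC)CC)[C@H](Br)C1 | intermediate
20 | 1-[(1R,3R,4S)-3-bromo-4-methyl-4-(triethylsilyloxy)cyclohexyl]ethan-1-one | CC(=O)[C@@H]1CC[C@](C)(O[Si](CC)(CC)CC)[C@H](Br)C1 | intermediate
21 | potassium enolate of 20 at the methyl side (not isolated) | [K+].[O-]C(=C)[C@@H]1CC[C@](C)(O[Si](CC)(CC)CC)[C@H](Br)C1 | intermediate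
22 | 1-[(1R,3R,4S)-3-bromo-4-methyl-4-(triethylsilyloxy)cyclohexyl]ethenyl trifluoromethanesulfonate | C=C(OS(=O)(=O)C(F)(F)F)[C@@H]1CC[C@](C)(O[Si](CC)(CC)CC)[C@H](Br)C1 | intermediate
23 | alkylzinc iodide from 14 (not isolated) | I[Zn]C[C@@H]1[C@@H](C(C)=C)CC[C@@](C)(O[Si](CC)(CC)CC)[C@@H]1O[Si](C)(C)C(C)(C)C | intermediate
24 | coupled tris-silyl ether of the target | C=C(C[C@@H]1[C@@H](C(C)=C)CC[C@@](C)(O[Si](CC)(CC)CC)[C@@H]1O[Si](C)(C)C(C)(C)C)[C@@H]1CC[C@](C)(O[Si](CC)(CC)CC)[C@H](Br)C1 | intermediate
25 | (1R,2R,3R,4S)-3-{2-[(1R,3R,4S)-3-bromo-4-hydroxy-4-methylcyclohexyl]prop-2-en-1-yl}-1-methyl-4-(prop-1-en-2-yl)cyclohexane-1,2-diol | C=C(C[C@@H]1[C@@H](C(=C)C)CC[C@@](C)(O)[C@@H]1O)[C@@H]1CC[C@](C)(O)[C@H](Br)C1 | target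

## Step count and least certain steps

Total: 18 steps. Longest linear sequence: 13 steps (steps 1–11, 17 and 18). The ring-B branch is 5 steps (steps 12–16).

Step 2 (key step). The most likely failure is loss of regio- and enantiocontrol through an uncatalysed or ester-directed cycloaddition, together with hydrolysis of the dienyl acetate in the aqueous acidic medium. The dienophile is activated at both ends, and the 2-methyl group of 2 opposes the directing effect of the acetoxy group. Fallback: setting out from 2 and 3, the enal is activated by a chiral cationic oxazaborolidine (protonated with triflimide) in CH2Cl2 at −78 °C. This replaces covalent iminium activation by Lewis-acid coordination of the formyl oxygen under anhydrous conditions; it gives the same aldehyde 4 and returns to the route there, with reduction to 5 as before (no new compound, F0).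

Step 14. The most likely failures are elimination of the alkoxyphosphonium ion to the cyclohexene (an axial hydrogen on C6b is antiperiplanar), participation of the neighbouring silyloxy oxygen leading to retention or an epoxide, and very slow substitution because bromide must pass the axial C4b–O bond. Fallback: setting out from 15, SOCl2 and Et3N give the cyclic sulfite F1. RuCl3 (cat.) with NaIO4 oxidises sulfur and at the same time cleaves the isopropenyl group, giving the cyclic sulfate ketone F2. LiBr in THF opens F2 at the secondary carbon C5b with inversion to the bromo sulfate F3, and catalytic H2SO4 with a little water in THF hydrolyses it to the bromohydrin ketone F4. TESOTf and 2,6-lutidine at −78 °C then return to the route at 20. Here the leaving group is tethered to the tertiary oxygen, so no epoxide can form and no separate protecting group sits on that oxygen during the substitution.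

Step 17. The most likely failures are β-hydride elimination from the alkylpalladium intermediate, slow transmetalation to the hindered 1,1-disubstituted vinylpalladium species, and protonation of the alkylzinc. Fallback: setting out from 14, iodine–lithium exchange with t-BuLi in Et2O at −78 °C and capture with B-methoxy-9-BBN give the borinate complex F5. This is coupled with 22 under B-alkyl Suzuki–Miyaura conditions (PdCl2(dppf), AsPh3, Cs2CO3, DMF/THF/H2O) and returns to the route at 24.

Step 6. The most likely failures are insufficient facial selectivity, if the silyloxy group does not fully block the upper face, and competing Baeyer–Villiger oxidation of the ketone. Fallback: setting out from 8, NaBH4 gives the secondary alcohol F6 (mixture at the carbinol, which is later removed). VO(acac)2 with t-BuOOH then epoxidises under direction by this bishomoallylic hydroxyl, which sits on the lower face, giving the epoxy alcohol F7. Dess–Martin oxidation returns to the route at 9.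

Step 3. The most likely failures are lactonisation of the C8 hydroxyl onto the carboxyl group during work-up and incomplete cleavage of the acetate. Fallback: setting out from 5, TBSCl and imidazole give the silyl ether F8. MeNH(OMe)·HCl with iPrMgCl then gives the hydroxy amide F9, with the acetate removed and no free primary hydroxyl present. TBSOTf and 2,6-lutidine return to the route at 7, at the cost of one step.

## Further compounds

F0 | step 2 | none | none
F1 | step 14 | cyclic sulfite of 15 | C=C(C)[C@@H]1CC[C@]2(C)OS(=O)O[C@H]2C1
F2 | step 14 | cyclic sulfate with acetyl group at C1b | CC(=O)[C@@H]1CC[C@]2(C)OS(=O)(=O)O[C@H]2C1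
F3 | step 14 | lithium salt of the C4b sulfate monoester with inverted C5b bromide | [Li+].CC(=O)[C@@H]1CC[C@](C)(OS(=O)(=O)[O-])[C@H](Br)C1
F4 | step 14 | 1-[(1R,3R,4S)-3-bromo-4-hydroxy-4-methylcyclohexyl]ethan-1-one | CC(=O)[C@@H]1CC[C@](C)(O)[C@H](Br)C1
F5 | step 17 | lithium B-alkyl-B-methoxy-9-borabicyclo[3.3.1]nonane ate complex from 14 | CO[B-]1(C[C@@H]2[C@@H](C(C)=C)CC[C@@](C)(O[Si](CC)(CC)CC)[C@@H]2O[Si](C)(C)C(C)(C)C)C2CCCC1CCC2.[Li+]
F6 | step 6 | secondary alcohol from reduction of 8 | CC(C)(C)[Si](C)(C)OC[C@@H]1[C@@H](C(C)O)CC=C(C)[C@@H]1O[Si](C)(C)C(C)(C)C
F7 | step 6 | epoxy alcohol, oxirane anti to the C6a silyloxy group | CC(C)(C)[Si](C)(C)OC[C@@H]1[C@@H](C(C)O)C[C@H]2O[C@@]2(C)[C@@H]1O[Si](C)(C)C(C)(C)C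
F8 | step 3 | primary TBS ether of 5 | CC(C)(C)[Si](C)(C)OC[C@@H]1[C@@H](C(=O)OCC)CC=C(C)[C@@H]1OC(C)=O
F9 | step 3 | Weinreb amide with free C6a hydroxyl and C8 OTBS | CC(C)(C)[Si](C)(C)OC[C@@H]1[C@@H](C(=O)N(C)OC)CC=C(C)[C@@H]1O
A1 | alternative 1 | tethered β-alkoxy enone (photosubstrate) | CC(=CC(=O)[C@@H]1CC[C@](C)(O[Si](CC)(CC)CC)[C@@H](O[Si](CC)(CC)CC)C1)O[C@@H]1C=CCC[C@@]1(C)O[Si](CC)(CC)CC
A2 | alternative 1 | hydroxy 1,5-diketone after equilibration at C2a | CC(=O)[C@H]1CC[C@@](C)(O[Si](CC)(CC)CC)[C@H](O)[C@@H]1CC(=O)[C@@H]1CC[C@](C)(O[Si](CC)(CC)CC)[C@@H](O[Si](CC)(CC)CC)C1
A3 | alternative 2 | ring-A vinyl ketone | C=CC(=O)C[C@@H]1[C@@H](C(=C)C)CC[C@@](C)(O[Si](CC)(CC)CC)[C@@H]1O[Si](CC)(CC)CC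
A4 | alternative 2 | isoprene | C=CC(C)=C
A5 | alternative 2 | C7 ketone carrying ring B as a 4-methylcyclohex-3-enyl group | O=C(C[C@@H]1[C@@H](C(=C)C)CC[C@@](C)(O[Si](CC)(CC)CC)[C@@H]1O[Si](CC)(CC)CC)[C@@H]1CCC(C)=CC1
A6 | alternative 3 | acyclic E-enone with remote prenyl group | CC(C)=CCC[C@@](C)(O[Si](CC)(CC)CC)[C@H](O[Si](CC)(CC)CC)/C=C/C(=O)[C@@H]1CC[C@](C)(O[Si](CC)(CC)CC)[C@@H](O[Si](CC)(CC)CC)C1
A7 | alternative 3 | cyclised ring-A C7 ketone | O=C(C[C@@H]1[C@@H](C(=C)C)CC[C@@](C)(O[Si](CC)(CC)CC)[C@@H]1O[Si](CC)(CC)CC)[C@@H]1CC[C@](C)(O[Si](CC)(CC)CC)[C@@H](O[Si](CC)(CC)CC)C1
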